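**Retrosynthetic overview**
1. Target ⇐ fully assembled lactone carrying three aryl methyl ethers and a tert-butyl ester, unmasked in one Lewis-acid dealkylation.
2. The lactone is the only ring made and is closed last through its alkyl C3–O bond: the benzoic acid oxygen displaces the activated ketone oxygen of an α-keto ester (deoxygenative O–H insertion). This fixes C3; C4 then settles trans by equilibration.
3. α-Keto ester ⇐ γ-oxalylation (vinylogous Claisen) of a 2-benzylfumarate with dimethyl oxalate (C3–C4 bond).
4. 2-Benzylfumarate ⇐ carboxylate-directed ortho C–H allylation of 2,4,5-trimethoxybenzoic acid with a Morita–Baylis–Hillman acetate (aryl–CH2 bond, E-alkene, side-chain esters already differentiated).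
5. Acetate ⇐ methyl acrylate + tert-butyl glyoxylate; the benzene ring is bought intact.

Assumption: tert-butyl glyoxylate is bought and distilled before use; the chiral phosphorus triamide of step 5 is prepared beforehand from P(NMe2)3 and commercial (1R,2R)-N,N′-dimethyl-1,2-diphenylethane-1,2-diamine and is not counted as a step; its sense of induction is assigned by model, and the mirror-image reagent is used if it proves opposite.

**Step 1**
Reactants: 1 methyl acrylate; 2 tert-butyl glyoxylate
Product: 3 racemic Morita–Baylis–Hillman alcohol (4-tert-butyl 1-methyl 3-hydroxy-2-methylidenebutanedioate)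
Conditions: DABCO (20 mol%), 1,4-dioxane, rt
Reagents that add atoms: none
Why: Morita–Baylis–Hillman reaction, in which the ammonium enolate from DABCO and the acrylate adds to the very electrophilic glyoxylate aldehyde; the racemic carbinol centre is erased in step 3.

**Step 2**
Reactants: 3 racemic Morita–Baylis–Hillman alcohol
Product: 4 allylic acetate (4-tert-butyl 1-methyl 3-acetoxy-2-methylidenebutanedioate; racemic)
Conditions: Ac2O, pyridine, DMAP (5 mol%), CH2Cl2, 0 °C to rt
Reagents that add atoms: acetic anhydride, CC(=O)OC(C)=O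
Why: DMAP-catalysed O-acetylation turns the secondary allylic hydroxyl into the leaving group needed for allylic transposition.

**Step 3**
Reactants: 5 2,4,5-trimethoxybenzoic acid; 4 allylic acetate
Product: 6 benzylfumarate acid (2-[(2E)-4-tert-butoxy-2-(methoxycarbonyl)-4-oxobut-2-en-1-yl]-3,4,6-trimethoxybenzoic acid)
Conditions: [RhCl2(C5Me5)]2 (2.5 mol%), AgSbF6 (10 mol%), NaOAc (30 mol%), ClCH2CH2Cl, 50 °C
Reagents that add atoms: none
Why: Carboxylate-directed C–H allylation by trivalent rhodium: the only ortho C–H is metalated, the acrylate alkene inserts and β-acetoxy elimination (formal SN2′) gives the more stable E (fumarate-type) alkene with the CH2 cis to the tert-butyl ester.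

**Step 4**
Reactants: 6 benzylfumarate acid; 7 dimethyl oxalate
Product: 8 α-keto ester acid (2-[(4E)-6-tert-butoxy-1-methoxy-4-(methoxycarbonyl)-1,2,6-trioxohex-4-en-3-yl]-3,4,6-trimethoxybenzoic acid; racemic at the benzylic carbon, keto form drawn, in equilibrium with enol and cyclic hemiketal forms)
Conditions: NaH (3 equiv), THF, 0 °C to rt; cold 1 M HCl work-up, used crude
Reagents that add atoms: none
Why: Vinylogous (γ) Claisen condensation: the dienolate from the benzylic CH2 is acylated reversibly by the oxalate and the reaction drains into the γ-acyl product, whose enolate is conjugated with the arene and both esters, while the bulky tert-butyl ester shields the α-carbon; the new C–H centre is racemic and labile.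

**Step 5**
Reactants: 8 α-keto ester acid
Product: 10 protected lactone (methyl (3S,4R)-4-[(1E)-3-tert-butoxy-1-(methoxycarbonyl)-3-oxoprop-1-en-1-yl]-5,6,8-trimethoxy-1-oxo-3,4-dihydro-1H-isochromene-3-carboxylate), via C4-epimeric lactone mixture 9 (not isolated)
Conditions: (4R,5R)-2-(dimethylamino)-1,3-dimethyl-4,5-diphenyl-1,3,2-diazaphospholidine (1.2 equiv), CH2Cl2, −78 to −20 °C; then DBU (5 mol%), 0 °C
Reagents that add atoms: none
Why: Proposed new method: the trivalent phosphorus triamide adds to the 1,2-dicarbonyl of the keto tautomer of 8 (Kukhtin–Ramirez adduct, an oxyphosphonium enolate), the neighbouring benzoic acid protonates C3 reversibly, and the resulting carboxylate closes the ring by a 6-exo-tet SN2 displacement of the phosphoramide oxide at C3, so the lactone C3–O bond forms with inversion inside a chiral ion pair in which the diphenyl-diamine backbone on phosphorus discriminates the two interconverting C3-epimeric oxyphosphonium species and delivers 3S, after which DBU equilibrates the acidic benzylic, γ-enoate C4–H through its dienolate to the trans (4R) isomer that keeps the side chain away from the peri methoxy group; the closest known reaction type is the phosphorus-mediated deoxygenative condensation (formal reductive O–H insertion) of α-keto esters with carboxylic acids, so far intermolecular and racemic.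

**Step 6**
Reactants: 10 protected lactone
Product: 11 target ((2E)-4-methoxy-4-oxo-3-[(3S,4R)-5,6,8-trihydroxy-3-(methoxycarbonyl)-1-oxo-3,4-dihydro-1H-isochromen-4-yl]but-2-enoic acid)
Conditions: BBr3 (8 equiv), CH2Cl2, −78 to 0 °C; degassed H2O quench, work-up under argon
Reagents that add atoms: none
Why: Lewis-acid dealkylation: BBr3 cleaves the three aryl methyl ethers (one chelation-assisted next to the lactone carbonyl, two as a vicinal pair) and the tert-butyl ester faster than the aliphatic methyl esters and the lactone at or below 0 °C, and no stereocentre is touched.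

**Compound list**
1 | methyl acrylate | C=CC(=O)OC | starting material
2 | tert-butyl glyoxylate (tert-butyl 2-oxoacetate) | O=CC(=O)OC(C)(C)C | starting material
3 | 4-tert-butyl 1-methyl 3-hydroxy-2-methylidenebutanedioate (racemic) | C=C(C(=O)OC)C(O)C(=O)OC(C)(C)C | intermediate
4 | 4-tert-butyl 1-methyl 3-acetoxy-2-methylidenebutanedioate (racemic) | C=C(C(=O)OC)C(OC(C)=O)C(=O)OC(C)(C)C | intermediate
5 | 2,4,5-trimethoxybenzoic acid | COc1cc(OC)c(OC)cc1C(=O)O | starting material
6 | 2-[(2E)-4-tert-butoxy-2-(methoxycarbonyl)-4-oxobut-2-en-1-yl]-3,4,6-trimethoxybenzoic acid | COC(=O)/C(=C/C(=O)OC(C)(C)C)Cc1c(OC)c(OC)cc(OC)c1C(=O)O | intermediate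
7 | dimethyl oxalate | COC(=O)C(=O)OC | starting material
8 | 2-[(4E)-6-tert-butoxy-1-methoxy-4-(methoxycarbonyl)-1,2,6-trioxohex-4-en-3-yl]-3,4,6-trimethoxybenzoic acid (racemic, keto form) | COC(=O)/C(=C/C(=O)OC(C)(C)C)C(C(=O)C(=O)OC)c1c(OC)c(OC)cc(OC)c1C(=O)O | intermediate
9 | methyl (3S)-4-[(1E)-3-tert-butoxy-1-(methoxycarbonyl)-3-oxoprop-1-en-1-yl]-5,6,8-trimethoxy-1-oxo-3,4-dihydro-1H-isochromene-3-carboxylate, mixture of C4 epimers (3S,4R and 3S,4S) | COC(=O)/C(=C/C(=O)OC(C)(C)C)C1c2c(OC)c(OC)cc(OC)c2C(=O)O[C@@H]1C(=O)OC | intermediate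
10 | methyl (3S,4R)-4-[(1E)-3-tert-butoxy-1-(methoxycarbonyl)-3-oxoprop-1-en-1-yl]-5,6,8-trimethoxy-1-oxo-3,4-dihydro-1H-isochromene-3-carboxylate | COC(=O)/C(=C/C(=O)OC(C)(C)C)[C@H]1c2c(OC)c(OC)cc(OC)c2C(=O)O[C@@H]1C(=O)OC | intermediate
11 | (2E)-4-methoxy-4-oxo-3-[(3S,4R)-5,6,8-trihydroxy-3-(methoxycarbonyl)-1-oxo-3,4-dihydro-1H-isochromen-4-yl]but-2-enoic acid | COC(=O)/C(=C/C(=O)O)[C@H]1c2c(O)c(O)cc(O)c2C(=O)O[C@@H]1C(=O)OC | target

**Step count and risks**
Total: 6 steps. Longest linear sequence: 6 steps (methyl acrylate to 11); compounds 5 and 7 enter convergently at steps 3 and 4.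

Most likely to fail, in this order: step 5, step 4, step 6.

Step 5 (the proposed new step). The phosphorus reagent may add to the fumarate instead of the dicarbonyl. The oxyphosphonium may eliminate toward the acidic C4–H instead of being displaced. The enol and hemiketal forms of 8 may not funnel through the keto form, and the level of asymmetric induction is unproven. In the DBU stage, base may open the lactone by E1cB or epimerise C3. The fallback uses known chemistry and sets out from 8. A dynamic kinetic asymmetric transfer hydrogenation (Noyori–Ikariya type) with RuCl(p-cymene)(TsDPEN) (divalent ruthenium; the enantiomer that gives the 3S alcohol) and HCO2H/Et3N in DMF reduces the ketone while C4 racemises through the enol, giving the (S)-hydroxy acid F2. Catalytic TsOH in toluene lactonises F2 by ordinary acyl substitution with retention at C3, which comes back to the route at 9; the DBU equilibration then gives 10.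

Step 4. Acylation may occur at the α-carbon next to the tert-butyl ester, and the enol of 8 can cyclise onto that ester to a 2-pyrone if warmed or left in acid. The fallback sets out from 6. LiN(SiMe3)2 and TBSCl in THF at −78 °C give the silyl ester silyl dienol ether F1. A Mukaiyama-type acylation of F1 with methyl chlorooxoacetate and ZnCl2 in CH2Cl2 at −78 °C is γ-selective for silyl dienol ethers. Buffered aqueous work-up removes both silyl groups and comes back to the route at 8.

Step 6. BBr3 may also cleave a methyl ester or open the lactone at C3, and the hydroxyhydroquinone product is air-sensitive. The fallback sets out from 10 and removes the methyl ethers oxidatively. Trifluoroacetic acid in CH2Cl2 frees the side-chain acid to give the tri-O-methyl acid F3. (NH4)2Ce(NO3)6 (tetravalent cerium) in aqueous MeCN at 0 °C oxidatively demethylates the para-disposed 5,8-dimethoxy pair to the 6-methoxy-5,8-quinone F4. Dilute aqueous HCl in THF hydrolyses the vinylogous methyl ester of F4 to the hydroxyquinone F5. Na2S2O4 in water/EtOAc reduces F5 to the hydroxyhydroquinone, which comes back to the route at 11.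

**Further compounds**
F1 | step 4 | tert-butyldimethylsilyl 2-[4-tert-butoxy-4-(tert-butyldimethylsilyloxy)-2-(methoxycarbonyl)buta-1,3-dien-1-yl]-3,4,6-trimethoxybenzoate (mixture of alkene isomers) | CC(C)(C)OC(O[Si](C)(C)C(C)(C)C)=CC(C(=O)OC)=Cc1c(OC)c(OC)cc(OC)c1C(=O)O[Si](C)(C)C(C)(C)C
F2 | step 5 | 2-[(2S,4E)-6-tert-butoxy-2-hydroxy-1-methoxy-4-(methoxycarbonyl)-1,6-dioxohex-4-en-3-yl]-3,4,6-trimethoxybenzoic acid (both C3-chain epimers) | COC(=O)/C(=C/C(=O)OC(C)(C)C)C(c1c(OC)c(OC)cc(OC)c1C(=O)O)[C@H](O)C(=O)OC
F3 | step 6 | (2E)-4-methoxy-4-oxo-3-[(3S,4R)-5,6,8-trimethoxy-3-(methoxycarbonyl)-1-oxo-3,4-dihydro-1H-isochromen-4-yl]but-2-enoic acid | COC(=O)/C(=C/C(=O)O)[C@H]1c2c(OC)c(OC)cc(OC)c2C(=O)O[C@@H]1C(=O)OC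
F4 | step 6 | (2E)-4-methoxy-3-[(3S,4R)-6-methoxy-3-(methoxycarbonyl)-1,5,8-trioxo-3,4,5,8-tetrahydro-1H-isochromen-4-yl]-4-oxobut-2-enoic acid | COC(=O)/C(=C/C(=O)O)[C@H]1C2=C(C(=O)C=C(OC)C2=O)C(=O)O[C@@H]1C(=O)OC
F5 | step 6 | (2E)-3-[(3S,4R)-6-hydroxy-3-(methoxycarbonyl)-1,5,8-trioxo-3,4,5,8-tetrahydro-1H-isochromen-4-yl]-4-methoxy-4-oxobut-2-enoic acid | COC(=O)/C(=C/C(=O)O)[C@H]1C2=C(C(=O)C=C(O)C2=O)C(=O)O[C@@H]1C(=O)OC
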